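**Plan** (target atom numbers C1–C15 are used for every intermediate)
1. Late cuts: the tiglate at O8, the lactone bond O6–C12 (ring B) and the C9 carbinol (back to a ketone). This exposes ring A, the ten-membered carbocycle, in which C8 carries OH, sits next to the C9 ketone and is joined through C7 to the exocyclic C11=C13 methylene.
2. That homoallylic alcohol beside a ketone that can enolise only at C8 is a [2,3]-Wittig retron: C7–C8 is cut and O8–C13 restored, giving a 13-membered α-allyloxy ketone (ring atoms C11, C7, C6–C1, C10, C9, C8, O8, C13).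
3. The macrocycle is cut at C7=C11 (Horner–Wadsworth–Emmons) and O8–C13 (oxa-Michael to a phosphonoacrylate); the C8–C7 chain is cut at C5–C6 (Nozaki–Hiyama–Kishi) and C2–C3 (boron aldol).
4. Forward: C8–C2 methyl ketone plus C3–C5 iodoenal, then C6–C7, the O8–C13 ether, the 13-membered ring, its contraction to ring A, acylation of O8, reduction at C9, and last ring B and unmasking of C1 and O10.
5. Stereochemistry: C10 from the resolved hydroxy ester; C3 by reagent-controlled aldol; C6 by oxazaborolidine reduction; C7 and C8 in the ring contraction (from C6 and the (E)-enoate); C9 by chelation-controlled reduction; the 4Z alkene from the iodoalkene.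

Key step: step 19

Remark on the chemistry: the (S)-enantiomer of 1 is assumed to be separable on a polysaccharide chiral phase, its configuration being confirmed before use. The C9 carbinol of 17 and 19–22 and the C11 centre of 19–21 are unassigned epimer mixtures (both become sp2 later), so their SMILES carry no descriptor there. Aldehyde 12 is taken as commercially available.

Step 1
Reactants: 1 ethyl 2-hydroxy-2-methylbut-3-enoate (racemate)
Product: 2 ethyl (2S)-2-hydroxy-2-methylbut-3-enoate
Conditions: preparative HPLC, cellulose tris(3,5-dimethylphenylcarbamate) phase, hexane/i-PrOH, rt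
Reagents that add atoms: none
Why: Chromatographic resolution on a chiral stationary phase separates the enantiomers without any bond change, so the C10 configuration is selected here and carried unchanged to the target.

Step 2
Reactants: 2 ethyl (2S)-2-hydroxy-2-methylbut-3-enoate
Product: 3 ethyl (2S)-2-(methoxymethoxy)-2-methylbut-3-enoate
Conditions: MOMCl, i-Pr2NEt, Bu4NI (cat.), CH2Cl2, 40 °C
Reagents that add atoms: chloromethyl methyl ether, COCCl
Why: Alkylation of the tertiary alcohol with an α-chloro ether (MOM ether formation) under amine base is standard and does not touch the quaternary C10.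

Step 3
Reactants: 3 ethyl (2S)-2-(methoxymethoxy)-2-methylbut-3-enoate
Product: 4 (2S)-N-methoxy-2-(methoxymethoxy)-N,2-dimethylbut-3-enamide
Conditions: MeNHOMe·HCl, i-PrMgCl, THF, −20 → 0 °C
Reagents that add atoms: N,O-dimethylhydroxylamine hydrochloride, CNOC.Cl
Why: Weinreb amide synthesis by aminolysis of the ester with the chloromagnesium amide works on α-quaternary, non-enolisable esters.

Step 4
Reactants: 4 (2S)-N-methoxy-2-(methoxymethoxy)-N,2-dimethylbut-3-enamide
Product: 5 (3S)-3-(methoxymethoxy)-3-methylpent-4-en-2-one (C8=C9 vinyl, C10, C1 ketone, C2 methyl)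
Conditions: MeMgBr, THF, 0 °C
Reagents that add atoms: methylmagnesium bromide, C[Mg]Br
Why: Weinreb ketone synthesis: the chelated tetrahedral intermediate stops the Grignard addition at the methyl ketone, which supplies C2.

Step 5
Reactants: 6 (Z)-3-iodo-2-methylprop-2-en-1-ol
Product: 7 (Z)-3-iodo-2-methylprop-2-enal
Conditions: MnO2, CH2Cl2, rt, dark
Reagents that add atoms: none
Why: Allylic alcohol oxidation with activated MnO2 is neutral and should keep the (Z)-iodoalkene geometry.

Step 6
Reactants: 5 (3S)-3-(methoxymethoxy)-3-methylpent-4-en-2-one; 7 (Z)-3-iodo-2-methylprop-2-enal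
Product: 9 β-hydroxy ketone (3S,10S,4Z)-aldol adduct, via diisopinocampheylboron enolate 8 (not isolated)
Conditions: (+)-Ipc2BCl, Et3N, Et2O, 0 °C; 7, −78 → −20 °C; H2O2, pH 7 buffer, MeOH, 0 °C
Reagents that add atoms: none
Why: Paterson boron aldol reaction of a methyl ketone: enolisation is possible only at C2, and the isopinocampheyl ligands of the (+)-reagent should direct attack to the si face of the enal, setting (3S) under reagent control, the minor C3 epimer being removed by chromatography.

Step 7
Reactants: 9 β-hydroxy ketone (3S,10S,4Z)-aldol adduct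
Product: 10 O3 TBS ether of 9
Conditions: TBSOTf, 2,6-lutidine, CH2Cl2, −78 °C
Reagents that add atoms: tert-butyldimethylsilyl triflate, CC(C)(C)[Si](C)(C)OS(=O)(=O)C(F)(F)F
Why: Silyl ether formation at −78 °C protects the β-hydroxyl before retro-aldol or elimination can set in.

Step 8
Reactants: 10 O3 TBS ether of 9
Product: 11 C1 ethylene ketal (C8=C9 vinyl, (10S)-OMOM, C1 dioxolane, (3S)-OTBS, (4Z)-5-iodo)
Conditions: (TMSOCH2)2, TMSOTf (cat.), CH2Cl2, −78 → −20 °C; pyridine
Reagents that add atoms: 1,2-bis(trimethylsilyloxy)ethane, C[Si](C)(C)OCCO[Si](C)(C)C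
Why: Noyori ketalisation, driven by formation of hexamethyldisiloxane, runs under aprotic low-temperature conditions that should spare the TBS and MOM ethers and the β-silyloxy ketone, the α-alkoxy group making the hindered C1 carbonyl more electrophilic.

Step 9
Reactants: 11 C1 ethylene ketal vinyl iodide; 12 2-[(4-methoxybenzyl)oxy]acetaldehyde
Product: 13 allylic alcohol with the C5–C6 bond formed (C6 epimer mixture, C7–OPMB)
Conditions: CrCl2, NiCl2 (cat.), DMSO, rt
Reagents that add atoms: none
Why: Nozaki–Hiyama–Kishi coupling: the alkenylchromium species forms with retention of the (Z)-geometry and adds chemoselectively to the aldehyde; the C6 epimers are not separated because C6 is oxidised next.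

Step 10
Reactants: 13 allylic alcohol (C6 epimer mixture)
Product: 14 (4Z)-enone (C6 ketone)
Conditions: Dess–Martin periodinane, NaHCO3, CH2Cl2, 0 °C → rt
Reagents that add atoms: none
Why: Dess–Martin oxidation under bicarbonate buffer should give the enone without isomerising the trisubstituted (Z)-alkene.

Step 11
Reactants: 14 (4Z)-enone
Product: 15 (6R)-allylic alcohol (3S,6R,10S,4Z)
Conditions: (R)-Me-CBS oxazaborolidine, catecholborane, toluene, −78 °C
Reagents that add atoms: none
Why: Corey–Bakshi–Shibata reduction with the alkenyl group as the large and CH2OPMB as the small substituent should give the (6R)-alcohol with the (R)-catalyst, catecholborane at −78 °C leaving the vinyl group untouched.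

Step 12
Reactants: 15 (6R)-allylic alcohol
Product: 16 3,6-bis-TBS ether
Conditions: TBSOTf, 2,6-lutidine, CH2Cl2, −78 → 0 °C
Reagents that add atoms: tert-butyldimethylsilyl triflate, CC(C)(C)[Si](C)(C)OS(=O)(=O)C(F)(F)F
Why: Silyl ether formation on the secondary allylic alcohol fixes O6 until the lactone is closed.

Step 13
Reactants: 16 3,6-bis-TBS ether
Product: 17 8,9-diol (C9 epimer mixture)
Conditions: OsO4 (cat.), NMO, acetone/H2O, 0 °C
Reagents that add atoms: N-methylmorpholine N-oxide, C[N+]1([O-])CCOCC1; water, O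
Why: Upjohn dihydroxylation: the terminal vinyl group should be osmylated much faster than the (Z)-trisubstituted C4=C5 alkene, which is shielded by two allylic silyloxy groups, and the C9 configuration is irrelevant because C9 is oxidised in step 18.

Step 14
Reactants: 17 8,9-diol; 18 trimethyl 2-phosphonoacrylate
Product: 19 O8–C13 ether phosphonate (C9 and C11 epimer mixtures)
Conditions: NaH, THF, 0 °C; 18, −40 °C; AcOH
Reagents that add atoms: none
Why: Oxa-Michael addition of the primary C8 alkoxide to the doubly activated phosphonoacrylate gives the stabilised phosphonoacetate anion, which is protonated on quench; the neopentyl C9 hydroxyl should not compete.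

Step 15
Reactants: 19 O8–C13 ether phosphonate
Product: 20 C7 primary alcohol
Conditions: DDQ, CH2Cl2/pH 7 buffer, 0 °C
Reagents that add atoms: none
Why: Oxidative cleavage of the PMB ether with DDQ is orthogonal to the silyl ethers, the ketal, the MOM ether and the phosphonate.

Step 16
Reactants: 20 C7 primary alcohol
Product: 21 C7 aldehyde
Conditions: TEMPO (cat.), PhI(OAc)2, CH2Cl2, rt
Reagents that add atoms: none
Why: TEMPO-catalysed oxidation is selective for the primary alcohol over the hindered secondary C9 hydroxyl and gives the α-silyloxy aldehyde under non-basic conditions.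

Step 17
Reactants: 21 C7 aldehyde
Product: 22 13-membered (7E)-enoate with C9 carbinol
Conditions: LiCl, i-Pr2NEt, MeCN, 1 mM, rt
Reagents that add atoms: none
Why: Intramolecular Horner–Wadsworth–Emmons olefination under Masamune–Roush conditions at high dilution closes the unstrained 13-membered ring; the α-branched phosphonate should give the (E)-enoate, which puts C6 cis to C13 in the ring, and the mild base spares the C6 centre.

Step 18
Reactants: 22 13-membered (7E)-enoate with C9 carbinol
Product: 23 13-membered α-allyloxy ketone (3S,6R,10S,4Z,7E)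
Conditions: Dess–Martin periodinane, NaHCO3, CH2Cl2, rt
Reagents that add atoms: none
Why: Dess–Martin oxidation of the one remaining free alcohol gives the C9 ketone without base, so the enoate and C6 are not disturbed.

Step 19
Reactants: 23 13-membered α-allyloxy ketone
Product: 25 ten-membered 8-hydroxy-9-ketone with the C7 acrylate (3S,6R,7R,8S,10S,4Z), via lithium (Z)-enolate 24 (not isolated)
Conditions: LiN(SiMe3)2, THF, −78 → −30 °C; AcOH, −78 °C
Reagents that add atoms: none
Why: LiN(SiMe3)2 can enolise 23 only at C8 (C10 is quaternary, C1 is a ketal), and the lithium enolate 24, held (Z) by chelation of lithium between O9 and O8, undergoes a [2,3]-sigmatropic (Wittig) shift through the five-membered envelope C8–O8–C13–C11–C7 in which C8 bonds to C7, O8–C13 breaks and the C11=C13 methylene and the C8 alkoxide appear; conjugate addition of C8 to the enoate followed by β-alkoxide loss would lead to the same product. The closest known reactions are the enolate [2,3]-Wittig rearrangement of α-allyloxy ketones and the [2,3]-Wittig ring contraction of 13-membered allylic ethers to ten-membered carbocycles. Ring A is therefore closed by ring contraction, the C7–C8 bond being made across the 13-membered ring within a five-centre cyclic transition state and not by an end-to-end medium-ring cyclisation. C7 is controlled by the C6 stereocentre: with H6 in the enoate plane facing C13H2 (allylic 1,3-strain) the ring bond C6–C5 and the incoming C8 lie on one face of C7 and the OTBS group on the other; C8 is controlled by the (E)-enoate, which keeps C6 cis to C13, so that with C9 exo on the envelope and cis to C6 the bridge C9–C10–C1–C2–C3–C4–C5–C6 leaves both termini on the same side, which gives H7 and H8 cis (7R,8S here, 7S,8S in the target after the change in CIP ranking). The step needs bonding at C8 ([2,3]) and not at C9 (anionic oxy-Claisen, [3,3]), for which the lithium counter-ion at low temperature, the acceptor character of C7 and the crowding that a C9–C7 bond next to quaternary C10 would create are relied on. Enolisation at C8 must also outrun deprotonation at C6, and the C8 alkoxide must not attack the C12 ester, which the higher acidity of the α-alkoxy ketone and a cold acetic acid quench should secure.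

Step 20
Reactants: 25 ten-membered 8-hydroxy-9-ketone; 26 tiglic acid
Product: 28 8-O-tigloyl 9-ketone, via tiglic 2,4,6-trichlorobenzoic anhydride 27 (not isolated)
Conditions: 26, 2,4,6-Cl3C6H2COCl, Et3N, toluene, rt; then 25, DMAP, rt
Reagents that add atoms: none
Why: Yamaguchi esterification through the mixed anhydride should acylate the hindered C8 hydroxyl faster than it can lactonise onto C12, and it removes the only free hydroxyl before the reduction.

Step 21
Reactants: 28 8-O-tigloyl 9-ketone
Product: 29 (9S)-alcohol (3S,6R,7R,8S,9S,10S)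
Conditions: Zn(BH4)2, Et2O, −30 °C
Reagents that add atoms: none
Why: Chelation-controlled (Cram-chelate) reduction: zinc bridges the C9 carbonyl and the C10 OMOM oxygen and hydride should enter from the side of the small C15 methyl group, giving the (9S)-alcohol, while the enoate and both esters are inert to Zn(BH4)2.

Step 22
Reactants: 29 (9S)-alcohol
Product: 31 6,12-lactone with C1 dioxolane and 10-OMOM, via dihydroxy methyl ester 30 (not isolated)
Conditions: HF·pyridine, pyridine, THF, 0 °C → rt; then TsOH (cat.), CH2Cl2, rt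
Reagents that add atoms: none
Why: Fluoride desilylation frees O3 and O6, and acid-catalysed lactonisation of the γ-hydroxy ester closes the five-membered ring B (5-exo-trig at C12, trans-fused at C6–C7) faster than the six-membered alternative through O9.

Step 23
Reactants: 31 6,12-lactone with C1 dioxolane and 10-OMOM
Product: 32 CNP0106709.2 (3S,6R,7S,8S,9S,10S,4Z)
Conditions: Me2BBr, CH2Cl2, −78 °C; aq. NaHCO3
Reagents that add atoms: water, O
Why: Lewis acid-mediated acetal cleavage with Me2BBr removes MOM ethers and dioxolanes at −78 °C, conditions that should leave the allylic alcohol, the β-hydroxy ketone, the tiglate and the α-methylene lactone intact.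

**Compound list**
1 | ethyl 2-hydroxy-2-methylbut-3-enoate (racemate) | C=CC(C)(O)C(=O)OCC | starting material
2 | ethyl (2S)-2-hydroxy-2-methylbut-3-enoate | C=C[C@](C)(O)C(=O)OCC | intermediate
3 | ethyl (2S)-2-(methoxymethoxy)-2-methylbut-3-enoate | C=C[C@](C)(OCOC)C(=O)OCC | intermediate
4 | (2S)-N-methoxy-2-(methoxymethoxy)-N,2-dimethylbut-3-enamide | C=C[C@](C)(OCOC)C(=O)N(C)OC | intermediate
5 | (3S)-3-(methoxymethoxy)-3-methylpent-4-en-2-one | C=C[C@](C)(OCOC)C(C)=O | intermediate
6 | (Z)-3-iodo-2-methylprop-2-en-1-ol | OC/C(C)=C\I | starting material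
7 | (Z)-3-iodo-2-methylprop-2-enal | O=C/C(C)=C\I | intermediate
8 | diisopinocampheylboron enolate of 5 (O-borylated C1=C2 enol, isopinocampheyl groups from (+)-Ipc2BCl) | C=C[C@](C)(OCOC)C(=C)OB([C@H]1C[C@H]2C[C@@H]([C@@H]1C)C2(C)C)[C@H]1C[C@H]2C[C@@H]([C@@H]1C)C2(C)C | intermediate
9 | (3S,6S,7Z)-6-hydroxy-8-iodo-3-(methoxymethoxy)-3,7-dimethylocta-1,7-dien-4-one (target numbering: 10S, C1 ketone, 3S carbinol, 4Z, 5-iodo) | C=C[C@](C)(OCOC)C(=O)C[C@H](O)/C(C)=C\I | intermediate
10 | O3 tert-butyldimethylsilyl ether of 9 | C=C[C@](C)(OCOC)C(=O)C[C@H](O[Si](C)(C)C(C)(C)C)/C(C)=C\I | intermediate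
11 | 2-[(2S)-2-(methoxymethoxy)but-3-en-2-yl]-2-[(2S,3Z)-2-(tert-butyldimethylsilyloxy)-4-iodo-3-methylbut-3-enyl]-1,3-dioxolane | C=C[C@](C)(OCOC)C1(OCCO1)C[C@H](O[Si](C)(C)C(C)(C)C)/C(C)=C\I | intermediate
12 | 2-[(4-methoxybenzyl)oxy]acetaldehyde | O=CCOCc1ccc(OC)cc1 | starting material
13 | C8–C7 chain, (3S,10S,4Z), C6 carbinol as epimer mixture, C7 PMB ether, C1 dioxolane, 3-OTBS, 10-OMOM | C=C[C@](C)(OCOC)C1(OCCO1)C[C@H](O[Si](C)(C)C(C)(C)C)/C(C)=C\C(O)COCc1ccc(OC)cc1 | intermediate
14 | (3S,10S,4Z)-C6 ketone (enone) of the C8–C7 chain | C=C[C@](C)(OCOC)C1(OCCO1)C[C@H](O[Si](C)(C)C(C)(C)C)/C(C)=C\C(=O)COCc1ccc(OC)cc1 | intermediate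
15 | (3S,6R,10S,4Z)-C6 allylic alcohol of the C8–C7 chain | C=C[C@](C)(OCOC)C1(OCCO1)C[C@H](O[Si](C)(C)C(C)(C)C)/C(C)=C\[C@@H](O)COCc1ccc(OC)cc1 | intermediate
16 | (3S,6R,10S,4Z)-3,6-bis(tert-butyldimethylsilyl) ether | C=C[C@](C)(OCOC)C1(OCCO1)C[C@H](O[Si](C)(C)C(C)(C)C)/C(C)=C\[C@@H](O[Si](C)(C)C(C)(C)C)COCc1ccc(OC)cc1 | intermediate
17 | (3S,6R,10S,4Z)-8,9-diol (C9 epimer mixture) | OCC(O)[C@](C)(OCOC)C1(OCCO1)C[C@H](O[Si](C)(C)C(C)(C)C)/C(C)=C\[C@@H](O[Si](C)(C)C(C)(C)C)COCc1ccc(OC)cc1 | intermediate
18 | trimethyl 2-phosphonoacrylate (methyl 2-(dimethoxyphosphoryl)prop-2-enoate) | C=C(C(=O)OC)P(=O)(OC)OC | starting material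
19 | O8–C13 ether bearing the C11 phosphonoacetate (C9 and C11 epimer mixtures), C7 PMB ether | COC(=O)C(COCC(O)[C@](C)(OCOC)C1(OCCO1)C[C@H](O[Si](C)(C)C(C)(C)C)/C(C)=C\[C@@H](O[Si](C)(C)C(C)(C)C)COCc1ccc(OC)cc1)P(=O)(OC)OC | intermediate
20 | C7 primary alcohol of 19 | COC(=O)C(COCC(O)[C@](C)(OCOC)C1(OCCO1)C[C@H](O[Si](C)(C)C(C)(C)C)/C(C)=C\[C@@H](O[Si](C)(C)C(C)(C)C)CO)P(=O)(OC)OC | intermediate
21 | C7 aldehyde of 19 | COC(=O)C(COCC(O)[C@](C)(OCOC)C1(OCCO1)C[C@H](O[Si](C)(C)C(C)(C)C)/C(C)=C\[C@@H](O[Si](C)(C)C(C)(C)C)C=O)P(=O)(OC)OC | intermediate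
22 | 13-membered oxacycle, (3S,6R,10S,4Z,7E), methyl ester on C11, C9 carbinol (epimer mixture) | COC(=O)/C1=C/[C@H](O[Si](C)(C)C(C)(C)C)/C=C(/C)[C@@H](O[Si](C)(C)C(C)(C)C)CC2(OCCO2)[C@@](C)(OCOC)C(O)COC1 | intermediate
23 | 13-membered α-allyloxy ketone, (3S,6R,10S,4Z,7E) | COC(=O)/C1=C/[C@H](O[Si](C)(C)C(C)(C)C)/C=C(/C)[C@@H](O[Si](C)(C)C(C)(C)C)CC2(OCCO2)[C@@](C)(OCOC)C(=O)COC1 | intermediate
24 | lithium (Z)-C8=C9 enolate of 23 | COC(=O)/C1=C/[C@H](O[Si](C)(C)C(C)(C)C)/C=C(/C)[C@@H](O[Si](C)(C)C(C)(C)C)CC2(OCCO2)[C@@](C)(OCOC)/C(O[Li])=C/OC1 | intermediate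
25 | ten-membered 8-hydroxy-9-ketone with methyl acrylate on C7, (3S,6R,7R,8S,10S,4Z) | C=C(C(=O)OC)[C@H]1[C@H](O[Si](C)(C)C(C)(C)C)/C=C(/C)[C@@H](O[Si](C)(C)C(C)(C)C)CC2(OCCO2)[C@@](C)(OCOC)C(=O)[C@H]1O | intermediate
26 | tiglic acid ((E)-2-methylbut-2-enoic acid) | C/C=C(\C)C(=O)O | starting material
27 | tiglic 2,4,6-trichlorobenzoic anhydride | C/C=C(\C)C(=O)OC(=O)c1c(Cl)cc(Cl)cc1Cl | intermediate
28 | 8-O-tigloyl 9-ketone, (3S,6R,7R,8S,10S,4Z) | C=C(C(=O)OC)[C@H]1[C@H](O[Si](C)(C)C(C)(C)C)/C=C(/C)[C@@H](O[Si](C)(C)C(C)(C)C)CC2(OCCO2)[C@@](C)(OCOC)C(=O)[C@H]1OC(=O)/C(C)=C/C | intermediate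
29 | 8-O-tigloyl (9S)-alcohol, (3S,6R,7R,8S,9S,10S,4Z) | C=C(C(=O)OC)[C@H]1[C@H](O[Si](C)(C)C(C)(C)C)/C=C(/C)[C@@H](O[Si](C)(C)C(C)(C)C)CC2(OCCO2)[C@@](C)(OCOC)[C@@H](O)[C@H]1OC(=O)/C(C)=C/C | intermediate
30 | 3,6-dihydroxy methyl ester, (3S,6R,7S,8S,9S,10S,4Z) | C=C(C(=O)OC)[C@H]1[C@H](O)/C=C(/C)[C@@H](O)CC2(OCCO2)[C@@](C)(OCOC)[C@@H](O)[C@H]1OC(=O)/C(C)=C/C | intermediate
31 | 6,12-lactone with C1 dioxolane and 10-OMOM, (3S,6R,7S,8S,9S,10S,4Z) | C=C1C(=O)O[C@@H]2/C=C(/C)[C@@H](O)CC3(OCCO3)[C@@](C)(OCOC)[C@@H](O)[C@@H](OC(=O)/C(C)=C/C)[C@@H]12 | intermediate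
32 | CNP0106709.2, (3S,6R,7S,8S,9S,10S,4Z)-3,9,10-trihydroxy-1-oxo-8-tigloyloxygermacra-4,11(13)-dien-6,12-olide | C=C1C(=O)O[C@@H]2/C=C(/C)[C@@H](O)CC(=O)[C@@](C)(O)[C@@H](O)[C@@H](OC(=O)/C(C)=C/C)[C@@H]12 | target

**Count and risks**
Total: 23 steps. Longest linear sequence: 22 steps (1 → 32 through steps 1–4 and 6–23; step 5 is a one-step side branch).

Step 19 (ring contraction). The enolate may leak into the [3,3] oxy-Claisen channel and bond C9 to C7, base may instead remove the C6 proton and erode that centre, or the enolate face may not be discriminated, giving the C8 epimer. The fallback changes the carbanion from a ketone enolate to a hydrazone azaenolate, for which the [2,3]-Wittig rearrangement of α-allyloxy ketone hydrazones is known and which is a stronger carbon nucleophile with little tendency to react at C9. Starting from 23, condensation with 1,1-dimethylhydrazine (AcOH cat., EtOH, 70 °C) would give the N,N-dimethylhydrazone F1. LDA (THF, −78 → 0 °C) would trigger the shift to the ring-contracted α-hydroxy hydrazone F2. Aqueous CuCl2 at pH 7 in THF would release the ketone and rejoin the route at 25.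

Step 17 (macrocyclic olefination). The β-alkoxy phosphonate anion may fragment by retro-oxa-Michael loss of the C8 alkoxide, the open chain may oligomerise, and the base may epimerise or isomerise the α-silyloxy β,γ-unsaturated aldehyde. The fallback closes the same C7=C11 bond by base-free ring-closing metathesis. Starting from 17, stannylene activation (Bu2SnO, toluene, reflux) and alkylation with methyl 2-(bromomethyl)acrylate (CsF, DMF) would give the O8 2-(methoxycarbonyl)allyl ether F3. DDQ would free the primary alcohol F4, TEMPO/PhI(OAc)2 would give the aldehyde F5, and Ph3P=CH2 (THF, −78 → 0 °C) the C6 vinyl compound F6. Ring-closing metathesis with the second-generation Hoveyda–Grubbs catalyst (toluene, 80 °C, 1 mM) would then give 22, where the route is rejoined.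

Step 8 (ketalisation). Addition of the diol to the hindered C1 carbonyl may be too slow, and forcing it may cause β-elimination of the C3 silyloxy group or loss of the MOM ether. The fallback masks the ketone with sulfur first and exchanges sulfur for oxygen afterwards. Starting from 10, ZnI2-catalysed thioketalisation with 1,2-bis(trimethylsilylthio)ethane (Et2O, rt), which is far less sensitive to hindrance, would give the 1,3-dithiolane F7. Oxidative transketalisation with PhI(OCOCF3)2 in ethylene glycol/MeCN at −20 °C would convert it into the dioxolane and rejoin the route at 11.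

**Further compounds**
F1 | step 19 | N,N-dimethylhydrazone of 23 at C9 | COC(=O)/C1=C/[C@H](O[Si](C)(C)C(C)(C)C)/C=C(/C)[C@@H](O[Si](C)(C)C(C)(C)C)CC2(OCCO2)[C@@](C)(OCOC)C(=NN(C)C)COC1
F2 | step 19 | ring-contracted 8-hydroxy C9 N,N-dimethylhydrazone | C=C(C(=O)OC)[C@H]1[C@H](O[Si](C)(C)C(C)(C)C)/C=C(/C)[C@@H](O[Si](C)(C)C(C)(C)C)CC2(OCCO2)[C@@](C)(OCOC)C(=NN(C)C)[C@H]1O
F3 | step 17 | O8 2-(methoxycarbonyl)allyl ether of 17 | COC(=O)C(=C)COCC(O)[C@](C)(OCOC)C1(OCCO1)C[C@H](O[Si](C)(C)C(C)(C)C)/C(C)=C\[C@@H](O[Si](C)(C)C(C)(C)C)COCc1ccc(OC)cc1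
F4 | step 17 | C7 primary alcohol of F3 | COC(=O)C(=C)COCC(O)[C@](C)(OCOC)C1(OCCO1)C[C@H](O[Si](C)(C)C(C)(C)C)/C(C)=C\[C@@H](O[Si](C)(C)C(C)(C)C)CO
F5 | step 17 | C7 aldehyde of F3 | COC(=O)C(=C)COCC(O)[C@](C)(OCOC)C1(OCCO1)C[C@H](O[Si](C)(C)C(C)(C)C)/C(C)=C\[C@@H](O[Si](C)(C)C(C)(C)C)C=O
F6 | step 17 | C6 vinyl diene for ring-closing metathesis | COC(=O)C(=C)COCC(O)[C@](C)(OCOC)C1(OCCO1)C[C@H](O[Si](C)(C)C(C)(C)C)/C(C)=C\[C@@H](O[Si](C)(C)C(C)(C)C)C=C
F7 | step 8 | C1 1,3-dithiolane of 10 | C=C[C@](C)(OCOC)C1(SCCS1)C[C@H](O[Si](C)(C)C(C)(C)C)/C(C)=C\I
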